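**Strategy.** The target is divided at its butenolide: the bond from lactone C3 to the vinyl group (Stille coupling) and the exocyclic lactone C5=CH bond (vinylogous aldol condensation) release a C22 polyenynal, 3-bromofuran-2(5H)-one and a vinylstannane carrying the triol ring. Everything rests on making that cyclohexane ring, with its trans C5/C6 diol, from an (S)-configured 4-ethynylcyclohex-3-enol whose C3 carbinol is antipodal to C3′ of the enyne ring. In one flask its C3 hydroxyl, homoallylic to the ring C5=C6 alkene, steers oxygen to the syn face and water then opens the oxirane at C5 with inversion, the C6 ethynyl group and the neopentyl C1 gem-dimethyl carbon deactivating C6; no target ring is closed.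

Key step: step 7

Remark: both six-membered rings carry carotenoid-type locants (C1 gem-dimethyl, C3 carbinol, C5 methyl-bearing carbon, C6 carbon bearing the side chain; primed for the enyne ring); the lactone is numbered as furan-2(5H)-one.
Remark: the triol ring of the target is (3R,5S,6S) and the enyne ring (3′R); the triol C3 is R although it has the spatial sense of the (S)-enynol, because C4 outranks C2 once C5 bears oxygen.
Remark: by the same change of ranking, the hydroxy-enone that leads to the (S)-enynol is (4R)-phorenol; the familiar enzymatic reductions of ketoisophorone lead to the other series, so a ligand-controlled transfer hydrogenation is used.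
Remark: the saturated silyloxy ketone of step 3 is carried as a mixture of epimers at its methyl-bearing α-carbon; all polyenes are handled under argon in dim light.

**Route**

Step 1
Reactants: 1 ketoisophorone (2,6,6-trimethylcyclohex-2-ene-1,4-dione)
Product: 2 (4R)-4-hydroxy-2,6,6-trimethylcyclohex-2-en-1-one [(R)-phorenol]
Conditions: RuCl(p-cymene)[(R,R)-TsDPEN] (1 mol%), KOH (cat.), i-PrOH, rt
Reagents that add atoms: none
Why: Noyori asymmetric transfer hydrogenation reduces only the unhindered enone carbonyl C4, and with the alkenyl flank in the role of the aryl group of an aryl alkyl ketone the (R,R)-ligand should give the (4R)-carbinol, whose sense and purity are to be checked chiroptically (the antipodal ligand is the remedy) and raised by crystallisation if needed.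

Step 2
Reactants: 2 (R)-phorenol
Product: 3 (4R)-4-[(tert-butyldimethylsilyl)oxy]-2,6,6-trimethylcyclohex-2-en-1-one
Conditions: TBSCl, imidazole, DMF, rt
Reagents that add atoms: tert-butyldimethylsilyl chloride, CC(C)(C)[Si](C)(C)Cl
Why: Silyl ether formation at the only hydroxyl; capping it prevents palladium-mediated isomerisation of the γ-hydroxy enone to the 1,4-dione in step 3 and O-triflation in step 4.

Step 3
Reactants: 3 silyl ether of (R)-phorenol
Product: 4 (4S)-4-[(tert-butyldimethylsilyl)oxy]-2,2,6-trimethylcyclohexan-1-one (C6 epimers)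
Conditions: H2 (1 atm), Pd/C, EtOAc, rt
Reagents that add atoms: none
Why: Heterogeneous catalytic hydrogenation saturates the enone C=C without touching the hindered ketone; C4 keeps its spatial arrangement (the descriptor changes only through the ranking of its ring neighbours) and the new C6 centre needs no control because it becomes sp2 in step 4.

Step 4
Reactants: 4 saturated silyloxy ketone
Product: 5 (4S)-4-[(tert-butyldimethylsilyl)oxy]-2,6,6-trimethylcyclohex-1-en-1-yl trifluoromethanesulfonate
Conditions: LiN(i-Pr)2, THF, −78 °C; PhNTf2, −78 °C to rt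
Reagents that add atoms: N-phenylbis(trifluoromethanesulfonimide), O=S(=O)(N(c1ccccc1)S(=O)(=O)C(F)(F)F)C(F)(F)F
Why: Deprotonation can occur only at C6 because C2 is quaternary, and O-sulfonylation of the lithium enolate gives the tetrasubstituted enol triflate (enol triflate formation).

Step 5
Reactants: 5 (S)-enol triflate; 6 trimethylsilylacetylene
Product: 7 tert-butyldimethyl({(1S)-3,5,5-trimethyl-4-[(trimethylsilyl)ethynyl]cyclohex-3-en-1-yl}oxy)silane
Conditions: Pd(PPh3)4 (5 mol%), CuI (10 mol%), Et3N, DMF, rt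
Reagents that add atoms: none
Why: Sonogashira coupling of the enol triflate with the terminal alkyne forms the ring C6–alkyne bond under mild amine conditions that leave the silyl ether untouched.

Step 6
Reactants: 7 doubly silylated enyne
Product: 8 (1S)-4-ethynyl-3,5,5-trimethylcyclohex-3-en-1-ol [(S)-enynol]
Conditions: TBAF, THF, 0 °C to rt
Reagents that add atoms: none
Why: Fluoride-induced desilylation cleaves the alkynyl C–Si bond and the silyl ether in one operation and leaves the C3 stereocentre untouched.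

Step 7
Reactants: 8 (S)-enynol
Product: 10 (1R,2S,4R)-1-ethynyl-2,6,6-trimethylcyclohexane-1,2,4-triol, via syn-epoxide 9 (not isolated)
Conditions: VO(acac)2 (5 mol%), t-BuOOH (1.2 equiv, in decane), toluene, rt to 40 °C; then THF, 1 M aq. H2SO4, 0 °C to rt (same flask)
Reagents that add atoms: tert-butyl hydroperoxide, CC(C)(C)OO; water, O
Why: VO(acac)2 is oxidised by t-BuOOH to a pentavalent vanadium alkylperoxo species that binds the C3 hydroxyl of 8 as an alkoxide and transfers oxygen within the complex to the face of the C5=C6 alkene syn to that hydroxyl (hydroxyl-directed epoxidation of a homoallylic cyclohexenol), which fixes C6 in syn-epoxide 9. Dilute acid then protonates the oxirane and water attacks C5 from the opposite face (acid-catalysed trans-diaxial epoxide hydrolysis of the Fürst–Plattner type), so C5 is set by inversion, the C5 and C6 hydroxyls end up trans and the C6 hydroxyl stays cis to the C3 hydroxyl. No ring of the target is closed: the only ring formed is the transient oxirane, made by syn oxygen transfer and opened again in the same flask. The step needs face selectivity in the oxygen transfer, secured by the single C3 carbinol, and site selectivity in the opening, secured by three concordant factors: the ethynyl group is net electron-withdrawing and destabilises cationic character at C6, backside approach to C6 is blocked by the neopentyl C1 gem-dimethyl carbon, and axial attack at C5 runs through the chair with the C3 hydroxyl equatorial whereas attack at C6 would force that hydroxyl axial against an axial C1 methyl. The C3 hydroxyl cannot intercept the protonated oxirane because it lies on the same face as the oxirane oxygen, and the terminal alkyne is inert to both reagents.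

Step 8
Reactants: 10 ethynyl triol
Product: 11 (1S,2S,4R)-2,6,6-trimethyl-1-[(E)-2-(tributylstannyl)ethenyl]cyclohexane-1,2,4-triol
Conditions: Bu3SnH (1.3 equiv, slow addition), PdCl2(PPh3)2 (3 mol%), THF, 0 °C to rt
Reagents that add atoms: tributyltin hydride, CCCC[SnH](CCCC)CCCC
Why: Palladium-catalysed hydrostannation is a syn addition and the fully substituted propargylic carbon C6, flanked by two further fully substituted carbons, sends tin to the terminal alkyne carbon, so the E-configured distal alkenylstannane should form without protection of the hydroxyls.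

Step 9
Reactants: 12 (4R,6R)-actinol [(4R,6R)-4-hydroxy-2,2,6-trimethylcyclohexan-1-one]
Product: 13 (4R,6R)-2,2,6-trimethyl-4-[(triethylsilyl)oxy]cyclohexan-1-one
Conditions: TESCl, imidazole, DMF, 0 °C to rt
Reagents that add atoms: triethylsilyl chloride, CC[Si](Cl)(CC)CC
Why: Silylation of the secondary alcohol; the triethylsilyl ether withstands the amide base, hydride, ylide and palladium steps that follow and can be removed at the end by buffered fluoride that a polyene butenolide tolerates.

Step 10
Reactants: 13 silyl ether of actinol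
Product: 14 (4R)-2,6,6-trimethyl-4-[(triethylsilyl)oxy]cyclohex-1-en-1-yl trifluoromethanesulfonate
Conditions: LiN(i-Pr)2, THF, −78 °C; PhNTf2, −78 °C to rt
Reagents that add atoms: N-phenylbis(trifluoromethanesulfonimide), O=S(=O)(N(c1ccccc1)S(=O)(=O)C(F)(F)F)C(F)(F)F
Why: As in step 4, enolisation is possible only towards C6 and O-triflation of the lithium enolate gives the tetrasubstituted enol triflate (enol triflate formation), erasing the C6 stereocentre of 13.

Step 11
Reactants: 14 (R)-enol triflate; 15 (E)-3-methylpent-2-en-4-yn-1-ol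
Product: 16 (2E)-3-methyl-5-{(4R)-2,6,6-trimethyl-4-[(triethylsilyl)oxy]cyclohex-1-en-1-yl}pent-2-en-4-yn-1-ol
Conditions: Pd(PPh3)4 (5 mol%), CuI (10 mol%), Et3N, DMF, rt
Reagents that add atoms: none
Why: Sonogashira coupling joins the enol triflate to the terminal alkyne of the E-enynol, which brings in the 9′E trisubstituted alkene with its geometry already fixed and tolerates the free primary alcohol.

Step 12
Reactants: 16 C15 allylic alcohol
Product: 17 (2E)-3-methyl-5-{(4R)-2,6,6-trimethyl-4-[(triethylsilyl)oxy]cyclohex-1-en-1-yl}pent-2-en-4-ynal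
Conditions: MnO2 (excess), CH2Cl2, rt, dark
Reagents that add atoms: none
Why: MnO2 oxidises the allylic alcohol selectively to the enal (allylic oxidation) under neutral conditions that should not isomerise the alkene.

Step 13
Reactants: 17 C15 enynal; 18 triethyl 4-phosphonocrotonate
Product: 19 ethyl (2E,4E,6E)-7-methyl-9-{(4R)-2,6,6-trimethyl-4-[(triethylsilyl)oxy]cyclohex-1-en-1-yl}nona-2,4,6-trien-8-ynoate
Conditions: 18, LiN(SiMe3)2, THF, −78 °C; then 17, −78 to 0 °C
Reagents that add atoms: none
Why: Horner–Wadsworth–Emmons olefination with the lithiated phosphonocrotonate reacts at the phosphorus-bearing carbon and should give the new disubstituted alkene with E geometry, as is usual for stabilised phosphonate anions.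

Step 14
Reactants: 19 C19 ester
Product: 20 (2E,4E,6E)-7-methyl-9-{(4R)-2,6,6-trimethyl-4-[(triethylsilyl)oxy]cyclohex-1-en-1-yl}nona-2,4,6-trien-8-yn-1-ol
Conditions: i-Bu2AlH (2.2 equiv), CH2Cl2, −78 °C
Reagents that add atoms: none
Why: i-Bu2AlH reduces the conjugated ester 1,2 to the allylic alcohol at low temperature (hydride reduction) without touching the silyl ether or the enyne.

Step 15
Reactants: 20 C19 allylic alcohol
Product: 21 (2E,4E,6E)-7-methyl-9-{(4R)-2,6,6-trimethyl-4-[(triethylsilyl)oxy]cyclohex-1-en-1-yl}nona-2,4,6-trien-8-ynal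
Conditions: MnO2 (excess), CH2Cl2, rt, dark
Reagents that add atoms: none
Why: Allylic oxidation with MnO2 as in step 12.

Step 16
Reactants: 21 C19 polyenynal; 22 2-(triphenylphosphoranylidene)propanal
Product: 23 (2E,4E,6E,8E)-2,9-dimethyl-11-{(4R)-2,6,6-trimethyl-4-[(triethylsilyl)oxy]cyclohex-1-en-1-yl}undeca-2,4,6,8-tetraen-10-ynal
Conditions: toluene, 60 °C, dark
Reagents that add atoms: none
Why: Wittig olefination with the formyl-stabilised ylide is E-selective and should stop after one homologation because the α-methyl enal formed is far less reactive towards this ylide than the unbranched polyenal.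

Step 17
Reactants: 24 furan-2(5H)-one
Product: 26 3-bromofuran-2(5H)-one, via dibromolactone 25 (not isolated)
Conditions: Br2, CH2Cl2, 0 °C to reflux; then Et3N, 0 °C
Reagents that add atoms: bromine, BrBr
Why: Anti addition of bromine to the butenolide alkene followed by base-induced loss of HBr through the acidic α-hydrogen gives the α-bromobutenolide (bromination–dehydrobromination).

Step 18
Reactants: 26 3-bromofuran-2(5H)-one; 23 C22 polyenynal
Product: 29 (5Z)-3-bromo-5-[(2E,4E,6E,8E)-2,9-dimethyl-11-{(4R)-2,6,6-trimethyl-4-[(triethylsilyl)oxy]cyclohex-1-en-1-yl}undeca-2,4,6,8-tetraen-10-yn-1-ylidene]furan-2(5H)-one, via silyloxyfuran 27 (not isolated), via aldol silyl ether 28 (not isolated)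
Conditions: TBSOTf, i-Pr2NEt, CH2Cl2, −78 °C to rt; then DBU, rt
Reagents that add atoms: none
Why: The amine and the silyl triflate convert 26 into 2-silyloxyfuran 27, which adds through its C5 to the silyl-activated aldehyde (vinylogous Mukaiyama aldol) to give 28, and DBU then removes the acidic C5 hydrogen and expels silanolate (E1cB elimination) to give the thermodynamically preferred Z-ylidene, in which the chain lies on the side of the ring oxygen.

Step 19
Reactants: 11 alkenylstannane triol; 29 bromo ylidenebutenolide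
Product: 30 C3′ triethylsilyl ether of the target
Conditions: Pd2(dba)3 (5 mol%), AsPh3 (40 mol%), NMP, rt to 40 °C, dark
Reagents that add atoms: none
Why: Stille coupling (oxidative addition of zerovalent palladium into the C3–Br bond of the α-bromobutenolide, transmetallation from the alkenylstannane aided by the weakly bound AsPh3 ligand, reductive elimination with retention of both alkene geometries) forms the lactone C3–vinyl bond under neutral conditions that spare the free triol.

Step 20
Reactants: 30 silyl ether of the target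
Product: 31 target
Conditions: HF·pyridine, pyridine, THF, 0 °C to rt
Reagents that add atoms: none
Why: Buffered HF·pyridine cleaves the triethylsilyl ether (desilylation) without base that could open the lactone or acid strong enough to ionise the tertiary allylic C6 hydroxyl.

**Compound list**

1 | ketoisophorone (2,6,6-trimethylcyclohex-2-ene-1,4-dione) | CC1=CC(=O)CC(C)(C)C1=O | starting material
2 | (4R)-4-hydroxy-2,6,6-trimethylcyclohex-2-en-1-one [(R)-phorenol] | CC1=C[C@H](O)CC(C)(C)C1=O | intermediate
3 | (4R)-4-[(tert-butyldimethylsilyl)oxy]-2,6,6-trimethylcyclohex-2-en-1-one | CC1=C[C@H](O[Si](C)(C)C(C)(C)C)CC(C)(C)C1=O | intermediate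
4 | (4S)-4-[(tert-butyldimethylsilyl)oxy]-2,2,6-trimethylcyclohexan-1-one, mixture of C6 epimers | CC1C[C@H](O[Si](C)(C)C(C)(C)C)CC(C)(C)C1=O | intermediate
5 | (4S)-4-[(tert-butyldimethylsilyl)oxy]-2,6,6-trimethylcyclohex-1-en-1-yl trifluoromethanesulfonate | CC1=C(OS(=O)(=O)C(F)(F)F)C(C)(C)C[C@@H](O[Si](C)(C)C(C)(C)C)C1 | intermediate
6 | trimethylsilylacetylene | C#C[Si](C)(C)C | starting material
7 | tert-butyldimethyl({(1S)-3,5,5-trimethyl-4-[(trimethylsilyl)ethynyl]cyclohex-3-en-1-yl}oxy)silane | CC1=C(C#C[Si](C)(C)C)C(C)(C)C[C@@H](O[Si](C)(C)C(C)(C)C)C1 | intermediate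
8 | (1S)-4-ethynyl-3,5,5-trimethylcyclohex-3-en-1-ol [(S)-enynol] | CC1=C(C#C)C(C)(C)C[C@@H](O)C1 | intermediate
9 | (1R,3R,6R)-6-ethynyl-1,5,5-trimethyl-7-oxabicyclo[4.1.0]heptan-3-ol (oxirane oxygen cis to the hydroxyl) | C#C[C@]1(O2)C(C)(C)C[C@@H](O)C[C@]12C | intermediate
10 | (1R,2S,4R)-1-ethynyl-2,6,6-trimethylcyclohexane-1,2,4-triol (ethynyl triol) | C#C[C@]1(O)C(C)(C)C[C@@H](O)C[C@]1(C)O | intermediate
11 | (1S,2S,4R)-2,6,6-trimethyl-1-[(E)-2-(tributylstannyl)ethenyl]cyclohexane-1,2,4-triol | CCCC[Sn](CCCC)(CCCC)/C=C/[C@]1(O)C(C)(C)C[C@@H](O)C[C@]1(C)O | intermediate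
12 | (4R,6R)-actinol [(4R,6R)-4-hydroxy-2,2,6-trimethylcyclohexan-1-one] | O=C1C(C)(C)C[C@H](O)C[C@H]1C | starting material
13 | (4R,6R)-2,2,6-trimethyl-4-[(triethylsilyl)oxy]cyclohexan-1-one | O=C1C(C)(C)C[C@H](O[Si](CC)(CC)CC)C[C@H]1C | intermediate
14 | (4R)-2,6,6-trimethyl-4-[(triethylsilyl)oxy]cyclohex-1-en-1-yl trifluoromethanesulfonate | CC1=C(OS(=O)(=O)C(F)(F)F)C(C)(C)C[C@H](O[Si](CC)(CC)CC)C1 | intermediate
15 | (E)-3-methylpent-2-en-4-yn-1-ol | C#C/C(C)=C/CO | starting material
16 | (2E)-3-methyl-5-{(4R)-2,6,6-trimethyl-4-[(triethylsilyl)oxy]cyclohex-1-en-1-yl}pent-2-en-4-yn-1-ol | CC1=C(C#C/C(C)=C/CO)C(C)(C)C[C@H](O[Si](CC)(CC)CC)C1 | intermediate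
17 | (2E)-3-methyl-5-{(4R)-2,6,6-trimethyl-4-[(triethylsilyl)oxy]cyclohex-1-en-1-yl}pent-2-en-4-ynal | CC1=C(C#C/C(C)=C/C=O)C(C)(C)C[C@H](O[Si](CC)(CC)CC)C1 | intermediate
18 | triethyl 4-phosphonocrotonate [ethyl (2E)-4-(diethoxyphosphoryl)but-2-enoate] | CCOC(=O)/C=C/CP(=O)(OCC)OCC | starting material
19 | ethyl (2E,4E,6E)-7-methyl-9-{(4R)-2,6,6-trimethyl-4-[(triethylsilyl)oxy]cyclohex-1-en-1-yl}nona-2,4,6-trien-8-ynoate | CC1=C(C#C/C(C)=C/C=C/C=C/C(=O)OCC)C(C)(C)C[C@H](O[Si](CC)(CC)CC)C1 | intermediate
20 | (2E,4E,6E)-7-methyl-9-{(4R)-2,6,6-trimethyl-4-[(triethylsilyl)oxy]cyclohex-1-en-1-yl}nona-2,4,6-trien-8-yn-1-ol | CC1=C(C#C/C(C)=C/C=C/C=C/CO)C(C)(C)C[C@H](O[Si](CC)(CC)CC)C1 | intermediate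
21 | (2E,4E,6E)-7-methyl-9-{(4R)-2,6,6-trimethyl-4-[(triethylsilyl)oxy]cyclohex-1-en-1-yl}nona-2,4,6-trien-8-ynal | CC1=C(C#C/C(C)=C/C=C/C=C/C=O)C(C)(C)C[C@H](O[Si](CC)(CC)CC)C1 | intermediate
22 | 2-(triphenylphosphoranylidene)propanal | CC(C=O)=P(c1ccccc1)(c1ccccc1)c1ccccc1 | starting material
23 | (2E,4E,6E,8E)-2,9-dimethyl-11-{(4R)-2,6,6-trimethyl-4-[(triethylsilyl)oxy]cyclohex-1-en-1-yl}undeca-2,4,6,8-tetraen-10-ynal | CC1=C(C#C/C(C)=C/C=C/C=C/C=C(C)/C=O)C(C)(C)C[C@H](O[Si](CC)(CC)CC)C1 | intermediate
24 | furan-2(5H)-one | O=C1OCC=C1 | starting material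
25 | trans-3,4-dibromodihydrofuran-2(3H)-one (racemic, one enantiomer drawn) | O=C1OC[C@H](Br)[C@H]1Br | intermediate
26 | 3-bromofuran-2(5H)-one | O=C1OCC=C1Br | intermediate
27 | 3-bromo-2-[(tert-butyldimethylsilyl)oxy]furan | CC(C)(C)[Si](C)(C)Oc1occc1Br | intermediate
28 | 3-bromo-5-[(2E,4E,6E,8E)-1-[(tert-butyldimethylsilyl)oxy]-2,9-dimethyl-11-{(4R)-2,6,6-trimethyl-4-[(triethylsilyl)oxy]cyclohex-1-en-1-yl}undeca-2,4,6,8-tetraen-10-yn-1-yl]furan-2(5H)-one, diastereomer mixture at the two new centres | CC1=C(C#C/C(C)=C/C=C/C=C/C=C(C)/C(O[Si](C)(C)C(C)(C)C)C2OC(=O)C(Br)=C2)C(C)(C)C[C@H](O[Si](CC)(CC)CC)C1 | intermediate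
29 | (5Z)-3-bromo-5-[(2E,4E,6E,8E)-2,9-dimethyl-11-{(4R)-2,6,6-trimethyl-4-[(triethylsilyl)oxy]cyclohex-1-en-1-yl}undeca-2,4,6,8-tetraen-10-yn-1-ylidene]furan-2(5H)-one | CC1=C(C#C/C(C)=C/C=C/C=C/C=C(C)/C=C2C=C(Br)C(=O)O/2)C(C)(C)C[C@H](O[Si](CC)(CC)CC)C1 | intermediate
30 | (5Z)-5-[(2E,4E,6E,8E)-2,9-dimethyl-11-{(4R)-2,6,6-trimethyl-4-[(triethylsilyl)oxy]cyclohex-1-en-1-yl}undeca-2,4,6,8-tetraen-10-yn-1-ylidene]-3-{(E)-2-[(1S,2S,4R)-1,2,4-trihydroxy-2,6,6-trimethylcyclohexyl]ethenyl}furan-2(5H)-one | CC1=C(C#C/C(C)=C/C=C/C=C/C=C(C)/C=C2C=C(/C=C/[C@]3(O)C(C)(C)C[C@@H](O)C[C@]3(C)O)C(=O)O/2)C(C)(C)C[C@H](O[Si](CC)(CC)CC)C1 | intermediate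
31 | (5Z)-5-[(2E,4E,6E,8E)-11-[(4R)-4-hydroxy-2,6,6-trimethylcyclohex-1-en-1-yl]-2,9-dimethylundeca-2,4,6,8-tetraen-10-yn-1-ylidene]-3-{(E)-2-[(1S,2S,4R)-1,2,4-trihydroxy-2,6,6-trimethylcyclohexyl]ethenyl}furan-2(5H)-one (CNP0163979.2) | CC1=C(C#C/C(C)=C/C=C/C=C/C=C(C)/C=C2C=C(/C=C/[C@]3(O)C(C)(C)C[C@@H](O)C[C@]3(C)O)C(=O)O/2)C(C)(C)C[C@H](O)C1 | target

**Totals**

Total step count: 20.
Longest linear sequence: 11 steps (12 to 31 through steps 9–16, 18, 19 and 20). The triol branch from 1 runs 10 steps (steps 1–8, 19, 20).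

**Steps most likely to fail, with fallbacks**

Step 7. Oxygen transfer from the vanadium peroxide to the hindered, alkyne-conjugated tetrasubstituted alkene may stall or lose face control. In the acid stage water may enter at C6, or the cationic C5 may lose a proton to give allylic alcohols. The fallback replaces substrate direction by reagent control on an allylic alcohol; it sets out from 5 and returns at 9. Methoxycarbonylation of 5 [Pd(OAc)2, dppp, CO (1 atm), MeOH, Et3N, DMF, 60 °C] should give the methyl cyclohexenecarboxylate F1, and i-Bu2AlH (CH2Cl2, −78 °C) the cyclohexenylmethanol F2. Sharpless asymmetric epoxidation [Ti(Oi-Pr)4, D-(−)-diethyl tartrate, t-BuOOH, 4 Å sieves, CH2Cl2, −20 °C] should then place the oxirane on the face syn to the C3 silyloxy group, giving the syn-epoxy alcohol F3. Dess–Martin oxidation should give the epoxy aldehyde F4, and Ohira–Bestmann alkynylation [dimethyl (1-diazo-2-oxopropyl)phosphonate, K2CO3, MeOH] the silyl ether of the ethynyl epoxide F5. TBAF releases 9, which is then opened to 10 in a separate flask with the aqueous acid of step 7, on purified material and free of oxidant. This fallback secures the oxygen delivery only; the opening still rests on the argument of step 7.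

Step 18. The silyl triflate may ionise the polyenylic silyl ether 28 to a delocalised cation that oligomerises, elimination may stay incomplete, or the new exocyclic alkene and the 9′ enyne alkene may scramble. The fallback separates the aldol from the elimination and avoids the silyl triflate in the presence of the polyene; it sets out from 26 and 23 and returns at 29. TIPSOTf and Et3N (CH2Cl2, 0 °C) should convert 26 into the isolable 3-bromo-2-(triisopropylsilyloxy)furan F6. BF3·OEt2 (CH2Cl2, −78 °C) then promotes its vinylogous Mukaiyama aldol addition to 23, giving the γ-(1-hydroxyalkyl) bromobutenolide F7 as a diastereomer mixture. Acetylation (Ac2O, Et3N, DMAP) gives the acetate F8, from which DBU eliminates acetic acid to the Z-ylidene 29.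

Step 19. Transmetallation from the hindered γ-hydroxy alkenylstannane may be slow, letting protodestannylation and homocoupling compete, and palladium may isomerise the polyene during a long reaction. The fallback exchanges tin for boron; it sets out from 10 and returns at 30. Copper-catalysed formal hydroboration of 10 (CuCl, Xantphos, NaOt-Bu, B2pin2, MeOH, THF, rt) should give the (E)-alkenyl pinacol boronate F9, with boron on the terminal carbon by syn addition. Suzuki–Miyaura coupling of F9 with 29 [Pd(dppf)Cl2, K3PO4, THF/H2O, rt to 40 °C] should give 30.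

**Further compounds**

F1 | step 7 | methyl (4S)-4-[(tert-butyldimethylsilyl)oxy]-2,6,6-trimethylcyclohex-1-ene-1-carboxylate | CC1=C(C(=O)OC)C(C)(C)C[C@@H](O[Si](C)(C)C(C)(C)C)C1
F2 | step 7 | [(4S)-4-[(tert-butyldimethylsilyl)oxy]-2,6,6-trimethylcyclohex-1-en-1-yl]methanol | CC1=C(CO)C(C)(C)C[C@@H](O[Si](C)(C)C(C)(C)C)C1
F3 | step 7 | [(1R,4R,6R)-4-[(tert-butyldimethylsilyl)oxy]-2,2,6-trimethyl-7-oxabicyclo[4.1.0]heptan-1-yl]methanol (oxirane syn to the silyloxy group) | OC[C@]1(O2)C(C)(C)C[C@@H](O[Si](C)(C)C(C)(C)C)C[C@]12C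
F4 | step 7 | (1S,4R,6R)-4-[(tert-butyldimethylsilyl)oxy]-2,2,6-trimethyl-7-oxabicyclo[4.1.0]heptane-1-carbaldehyde | O=C[C@]1(O2)C(C)(C)C[C@@H](O[Si](C)(C)C(C)(C)C)C[C@]12C
F5 | step 7 | tert-butyl{[(1R,3R,6R)-6-ethynyl-1,5,5-trimethyl-7-oxabicyclo[4.1.0]heptan-3-yl]oxy}dimethylsilane | C#C[C@]1(O2)C(C)(C)C[C@@H](O[Si](C)(C)C(C)(C)C)C[C@]12C
F6 | step 18 | 3-bromo-2-[(triisopropylsilyl)oxy]furan | CC(C)[Si](Oc1occc1Br)(C(C)C)C(C)C
F7 | step 18 | 3-bromo-5-[(2E,4E,6E,8E)-1-hydroxy-2,9-dimethyl-11-{(4R)-2,6,6-trimethyl-4-[(triethylsilyl)oxy]cyclohex-1-en-1-yl}undeca-2,4,6,8-tetraen-10-yn-1-yl]furan-2(5H)-one, diastereomer mixture | CC1=C(C#C/C(C)=C/C=C/C=C/C=C(C)/C(O)C2OC(=O)C(Br)=C2)C(C)(C)C[C@H](O[Si](CC)(CC)CC)C1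
F8 | step 18 | acetate of F7, diastereomer mixture | CC1=C(C#C/C(C)=C/C=C/C=C/C=C(C)/C(OC(C)=O)C2OC(=O)C(Br)=C2)C(C)(C)C[C@H](O[Si](CC)(CC)CC)C1
F9 | step 19 | (1S,2S,4R)-2,6,6-trimethyl-1-[(E)-2-(4,4,5,5-tetramethyl-1,3,2-dioxaborolan-2-yl)ethenyl]cyclohexane-1,2,4-triol | CC1(C)OB(/C=C/[C@]2(O)C(C)(C)C[C@@H](O)C[C@]2(C)O)OC1(C)C
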